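One percentage point of the charge that ends in chains is worth 5.00 monomer units per initiator in the next flask, which charges 500 free monomer per initiator.

all flasks: initiator 0.10 mM
- Thursday's: free monomer 0.070 M; transfer agent 5 mM; protic impurity 5 mM; run made earlier
- Monday's: free monomer 0.11 M; transfer agent 5 mM; protic impurity 5 mM; run made earlier
- flask: free monomer 0.050 M; transfer agent 5.00 mM; protic impurity 5.00 mM; time 12 min

| run | time / min | monomer in chains / % | free monomer / % |
|---|---|---|---|
| Thursday's | 2.00 | 30 | 20 |
| Thursday's | 4.00 | 34 | 6 |
| Thursday's | 5.00 | 38 | 2 |
| Thursday's | 8.00 | 40 | 3 |
| Monday's | 0.500 | 15 | 67 |
| Monday's | 1.33 | 29 | 37 |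
| Monday's | 3.00 | 37 | 12 |
| Monday's | 8.00 | 37 | 0 |

(scatter of a reading: 1.5 percentage points)

- the average divides the monomer in chains by the number of chains begun, living and dead together
- the earlier runs do not show the number of chains; that part of a forecast is a guess

* whether the average number of monomer units in a chain (chains begun, living or dead) reaches 100 by 12 min (no / yes)
* average number of monomer units in a chain (chains begun, living or dead) at 12 min

Monomer in chains over free monomer charged is a share of the charge, and time drops out of it once free monomer is nearly gone. This share, the selectivity, reads 40 % at the end of Thursday's run and 37 % at the end of Monday's, with a mean of 0.385 of the charge.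

Multiplied by free monomer per initiator, the share gives the ceiling length, the length if each initiator begins one chain and the transfer agent and protic impurity begin none. For the next flask it is 193, about twice the 100 wanted.

The runs show no chain count, so what follows is my own bet. Between 3.00 min and 8.00 min in Monday's run, free monomer loses 12 percentage points while monomer in chains gains 0 points, less than the loss, each reading carrying a scatter of 1.5 points. I read that, for Monday's run, as ends that stop growing with no fresh chains taking over. On that bet the next flask is charged as written, with the initiator left unchanged, and I expect a length near the ceiling, which stands above the 100 wanted.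

The forecast answers no, with a length of 6, its chain count being “a guess, not measured”. The flask answers yes, with a length of 179 at 12 min.

    free monomer + initiator → living end + monomer in chains (k = 1.60 M⁻¹ s⁻¹)
    free monomer + living end → monomer in chains + living end, rate k2*[living end]*[free monomer] (k = 77.0 M⁻¹ s⁻¹)
    living end + transfer agent → dead chain (kL = 1.10 M⁻¹ s⁻¹)
    free monomer → uncatalysed product (k = 0.00640 s⁻¹)
    protic impurity + free monomer → quenched substrate (k = 14.0 M⁻¹ s⁻¹)

At 12 min the flask holds 0.999 chains, dead and living, per initiator charged. Its length of 179 stands below the ceiling, at 0.927 of 193. For Monday's run, 37 % in chains and 1100 free monomer per initiator put the ceiling at 407.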